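**Assumption (one line):** the SMILES is taken as definitive, i.e. trans-fused rings with 6S,7S in the keto half and 3′R,6′S,7′S in the hydroxy half (3′-OH cis to the 6′-methyl). Locants used below, per half: O1, C2 (CMe2), C3 (C=O or CHOH), C4, C5, C6 (quaternary, Me), C7 (O–CH), C8, C9, C10 (C–Me), C11 (bears linker), C12 (linker CH2); primes for the hydroxy half.

## Retrosynthetic overview

1. The only unsymmetrical element (C3 ketone vs C3′ alcohol) is set last, by catalyst-controlled mono-reduction of a C2-symmetric 3,3′-diketone.
2. That diketone comes from a bis(exocyclic-methylene) diol by oxidation and acid transposition of both C10=CH2 into the tetrasubstituted C10=C11 alkenes.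
3. Key step: all four rings form in one operation from an acyclic C2-symmetric tetraepoxy bis(allylsilane). It makes two O1–C2 and two C6–C11 bonds; in each half the oxepane oxygen bridges first (bicyclic epoxonium), then the cyclohexane closes.
4. The cascade substrate comes from a C28 tetraene bis(vinyl triflate) by one Shi tetra-epoxidation (sets C6, C7, C6′, C7′) and Pd/Me3SiCH2MgCl coupling.
5. The tetraene comes from a four-component coupling of two acylsilanes (geranyl bromide + N-acetylmorpholine) and two vinyllithiums, which forms C12–C12′.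

## Forward route

**Step 1**
Reactants: 1, geranyl bromide; 2, N-acetylmorpholine
Product: 3, (4E)-5,9-dimethyl-1-(morpholin-4-yl)deca-4,8-dien-1-one
Conditions: LDA, THF, −78 °C; then 1, −78 → 0 °C
Reagents that add atoms: none (both partners are numbered reactants)
Why: SN2 C-alkylation of the amide lithium enolate by a primary allylic bromide; the E-alkene is untouched and no stereocentre is formed.

**Step 2**
Reactants: 3
Product: 4, (4E)-1-[dimethyl(phenyl)silyl]-5,9-dimethyldeca-4,8-dien-1-one (acylsilane)
Conditions: PhMe2SiLi (1.2 equiv), THF, −78 °C; aq. NH4Cl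
Reagents that add atoms: dimethylphenylsilyllithium, [Li][Si](C)(C)c1ccccc1
Why: Acyl substitution of a morpholine amide by a silyl anion; the chelated tetrahedral intermediate (Weinreb-type) collapses only on work-up, so no over-addition occurs.

**Step 3**
Reactants: 4 (2 equiv); 5, vinyllithium (2 equiv, generated in situ from tetravinyltin and MeLi)
Product: 6, (6E,10Z,14Z,18E)-10,15-bis{[dimethyl(phenyl)silyl]oxy}-2,6,19,23-tetramethyltetracosa-2,6,10,14,18,22-hexaene
Conditions: Et2O/THF, −78 → −40 °C; then I2 (0.5 equiv per 4), −78 °C
Reagents that add atoms: none beyond reactants 4 and 5 (vinyllithium, [Li]C=C)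
Why: Four-component coupling: 1,2-addition, [1,2]-Brook rearrangement to the Li-chelated (Z)-siloxyallyllithium, then iodine-mediated oxidative (Wurtz-type) homocoupling at the primary termini forms C12–C12′. The Z geometry places C9 trans to C12, but it is not critical because C11 ends up sp2.

**Step 4**
Reactants: 6
Product: 7, (6E,10Z,14Z,18E)-2,6,19,23-tetramethyltetracosa-2,6,10,14,18,22-hexaene-10,15-diyl bis(trifluoromethanesulfonate)
Conditions: CsF, PhNTf2, DME, 23 °C
Reagents that add atoms: N-phenylbis(trifluoromethanesulfonimide), O=S(=O)(N(c1ccccc1)S(=O)(=O)C(F)(F)F)C(F)(F)F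
Why: Fluoride desilylation gives the regio- and geometry-defined caesium enolate, which is O-triflated in situ with retention of alkene geometry (enol triflate formation).

**Step 5**
Reactants: 7
Product: 8, (3S,6S,7S,18S,19S,22S,10Z,14Z)-2,3:6,7:18,19:22,23-tetraepoxy-2,6,19,23-tetramethyltetracosa-10,14-diene-10,15-diyl bis(triflate)
Conditions: ent-Shi ketone (L-fructose-derived, from L-sorbose), Oxone, K2CO3, Bu4NHSO4, MeCN–DMM/aq. borate buffer (pH 10.5), 0 °C
Reagents that add atoms: Oxone (potassium peroxymonosulfate), [K+].[O-]S(=O)(=O)OO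
Why: Shi asymmetric epoxidation (chiral dioxirane, spiro transition state). The L-series ketone gives the (S)- and (S,S)-epoxides of the four electron-rich trisubstituted alkenes, while the electron-poor vinyl triflate C=C bonds are not oxidised; this sets C6, C7, C6′, C7′ (C3/C3′ are later oxidised).

**Step 6**
Reactants: 8
Product: 9, (3S,6S,7S,18S,19S,22S,10Z,14Z)-2,3:6,7:18,19:22,23-tetraepoxy-2,6,19,23-tetramethyl-10,15-bis[(trimethylsilyl)methyl]tetracosa-10,14-diene
Conditions: Me3SiCH2MgCl, Pd(PPh3)4 (10 mol %), THF, 0 → 23 °C
Reagents that add atoms: (trimethylsilyl)methylmagnesium chloride, C[Si](C)(C)C[Mg]Cl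
Why: Kumada-type Pd cross-coupling of a vinyl triflate with a β-hydrogen-free Grignard reagent, with retention of geometry; hindered trisubstituted epoxides tolerate the reagent at ≤23 °C, and the new CH2 becomes the C10 methyl carbon.

**Step 7 (key step)**
Reactants: 9
Product: 10, 1,2-bis[(3S,5aS,6R,9aS)-3-hydroxy-2,2,5a-trimethyl-7-methylidenedecahydro-1-benzoxepin-6-yl]ethane (locants: 3S,6S,7S,11R in each half; C10=CH2)
Conditions: TMSOTf (3 equiv), 2,6-di-tert-butyl-4-methylpyridine (4 equiv), CH2Cl2, −78 °C; then Bu4NF, THF, 0 °C
Reagents that add atoms: none (transient O-TMS ethers are cleaved by fluoride; SiMe3 is lost)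
Why: Proposed new method: at each terminus the silylated 2,3-epoxide is opened at tertiary C2 by the 6,7-epoxide oxygen, and the resulting bicyclic epoxonium is opened at tertiary C6 by the allylsilane (SE2′, chair, anti to oxygen). Inversion at C6 with retention at C7 and C3 gives the trans-fused (6S,7S) oxepane–cyclohexane, and the β-silyl cation collapses at once to C10=CH2, so the two ends do not cross-react (C11 is set R but erased in step 9). Closest known reactions: TMSOTf-promoted tandem endo-oxacyclisation/carbacyclisation of 1,5-diepoxides with π-nucleophiles, and two-directional allylsilane-terminated epoxy-polyene tetracyclisation to onoceranes.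

**Step 8**
Reactants: 10
Product: 11, 1,2-bis[(5aS,6R,9aS)-2,2,5a-trimethyl-7-methylidene-3-oxodecahydro-1-benzoxepin-6-yl]ethane
Conditions: Dess–Martin periodinane, NaHCO3, CH2Cl2, 23 °C
Reagents that add atoms: none
Why: Dess–Martin oxidation of both hindered secondary alcohols under buffered, non-acidic conditions; alkenes and ethers are inert, and the cascade-derived C3 configuration (opposite to the target) is erased.

**Step 9**
Reactants: 11
Product: 12, 1,2-bis[(5aS,9aS)-2,2,5a,7-tetramethyl-3-oxo-2,3,4,5,5a,8,9,9a-octahydro-1-benzoxepin-6-yl]ethane (C2-symmetric diketone, both alkenes C10=C11)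
Conditions: p-TsOH·H2O (0.3 equiv), benzene, 60 °C, monitored
Reagents that add atoms: none
Why: Acid-catalysed exo-to-endo alkene isomerisation via the tertiary C10 cation to the thermodynamically preferred tetrasubstituted alkene (the α-onocerin → β-onocerin type). It is run at the diketone stage because the α-keto C2–O bond cannot ionise; C6 and C7 are untouched.

**Step 10**
Reactants: 12
Product: 13, target
Conditions: (S)-Me-CBS (0.3 equiv), catecholborane (about 1 equiv), toluene, −40 °C, quenched near 50% conversion; recovered 12 and over-reduced diol (after Dess–Martin re-oxidation) recycled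
Reagents that add atoms: none (hydride only)
Why: Corey–Bakshi–Shibata reduction; the catalyst differentiates the quaternary C2 (large) from C4H2 (small), and the (S)-catalyst delivers the (3′R)-alcohol. The two ketones are remote and equivalent, so mono-reduction is statistical (about 45–50% per pass); catecholborane does not hydroborate the tetrasubstituted alkenes.

## Compound list

1 | geranyl bromide, (2E)-1-bromo-3,7-dimethylocta-2,6-diene | BrC/C=C(\C)CCC=C(C)C | starting material
2 | N-acetylmorpholine | CC(=O)N1CCOCC1 | starting material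
3 | (4E)-5,9-dimethyl-1-(morpholin-4-yl)deca-4,8-dien-1-one | O=C(CC/C=C(\C)CCC=C(C)C)N1CCOCC1 | intermediate
4 | (4E)-1-[dimethyl(phenyl)silyl]-5,9-dimethyldeca-4,8-dien-1-one | O=C(CC/C=C(\C)CCC=C(C)C)[Si](C)(C)c1ccccc1 | intermediate
5 | vinyllithium | [Li]C=C | starting material (in situ from tetravinyltin/MeLi)
6 | (6E,10Z,14Z,18E)-10,15-bis(dimethylphenylsilyloxy)-2,6,19,23-tetramethyltetracosa-2,6,10,14,18,22-hexaene | C(/C=C(\O[Si](C)(C)c1ccccc1)CC/C=C(\C)CCC=C(C)C)C/C=C(\O[Si](C)(C)c1ccccc1)CC/C=C(\C)CCC=C(C)C | intermediate
7 | corresponding 10,15-bis(triflate) | C(/C=C(\OS(=O)(=O)C(F)(F)F)CC/C=C(\C)CCC=C(C)C)C/C=C(\OS(=O)(=O)C(F)(F)F)CC/C=C(\C)CCC=C(C)C | intermediate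
8 | (3S,6S,7S,18S,19S,22S)-tetraepoxy bis(triflate) | C(/C=C(\OS(=O)(=O)C(F)(F)F)CC[C@@H]1O[C@@]1(C)CC[C@@H]1OC1(C)C)C/C=C(\OS(=O)(=O)C(F)(F)F)CC[C@@H]1O[C@@]1(C)CC[C@@H]1OC1(C)C | intermediate
9 | (3S,6S,7S,18S,19S,22S)-tetraepoxy bis(allylsilane) | C(/C=C(\C[Si](C)(C)C)CC[C@@H]1O[C@@]1(C)CC[C@@H]1OC1(C)C)C/C=C(\C[Si](C)(C)C)CC[C@@H]1O[C@@]1(C)CC[C@@H]1OC1(C)C | intermediate
10 | bis(exo-methylene) diol, (3S,6S,7S,11R) in each half | C([C@@H]1C(=C)CC[C@@H]2OC(C)(C)[C@@H](O)CC[C@@]12C)C[C@@H]1C(=C)CC[C@@H]2OC(C)(C)[C@@H](O)CC[C@@]12C | intermediate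
11 | bis(exo-methylene) 3,3′-diketone | C([C@@H]1C(=C)CC[C@@H]2OC(C)(C)C(=O)CC[C@@]12C)C[C@@H]1C(=C)CC[C@@H]2OC(C)(C)C(=O)CC[C@@]12C | intermediate
12 | C2-symmetric 3,3′-diketone with tetrasubstituted C10=C11 alkenes, (6S,7S,6′S,7′S) | CC1=C(CCC2=C(C)CC[C@@H]3OC(C)(C)C(=O)CC[C@@]23C)[C@]2(C)CCC(=O)C(C)(C)O[C@H]2CC1 | intermediate
13 | target, (6S,7S,3′R,6′S,7′S) | CC1=C(CCC2=C(C)CC[C@@H]3OC(C)(C)[C@H](O)CC[C@@]23C)[C@]2(C)CCC(=O)C(C)(C)O[C@H]2CC1 | target

## Summary

Total steps: 10. Longest linear sequence: 10 (from geranyl bromide; the route is linear with one dimerising step).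

Three steps most likely to fail, with fallbacks:

1. **Step 7 (two-directional double cascade).** Risks are internal-epoxide activation first, 6-exo (tetrahydropyran) leakage, and incomplete second-end cyclisation. Fallback: give up the two-directional ring formation. Diepoxidise commercial (E,E)-farnesyl acetate (ent-Shi; the allylic alkene is spared), run the same TMSOTf oxa/carbacyclisation on this C15 unit, transpose the alkene, convert C12–OAc to the allylic bromide, and join two bicycles at C12–C12′ by Ti(III)-mediated reductive homocoupling. This rejoins the route at the diol/diketone stage.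

2. **Step 9 (exo → tetrasubstituted isomerisation).** Risks are a Δ9,10 trisubstituted isomer at equilibrium, Wagner–Meerwein methyl shift from C6, or transannular C10–C10′ cyclisation (γ-onocerin type). Fallback: replace the cationic manifold with a carbocation-free alkene transposition, either metal-hydride hydrogen-atom-transfer isomerisation (Co(salen)/PhSiH3) or an SO2 ene/retro-ene sequence, neither of which can trigger skeletal rearrangement.

3. **Step 5 (fourfold Shi epoxidation beside two vinyl triflates).** Risks are incomplete conversion, diastereomer build-up and triflate loss. Fallback: move the oxidation to the start. Epoxidise amide 3 (two alkenes, no competing functionality) and carry the (S,S,S)-diepoxide through acylsilane formation, the four-component coupling and triflation, accepting epoxide exposure to silyl- and vinyllithium at −78 °C.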